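**Plan**
- The target is 1-(2,6-dihydroxyphenyl)-9-(4-hydroxy-3-methoxyphenyl)nonan-1-one: ring A (the guaiacol ring) and ring B are joined by eight CH2 groups (C2–C9) and the ketone C1. The two hydroxyls of ring B sit on C2' and C6', the two carbons flanking C1', which carries the only carbonyl, so that carbonyl oxygen can deliver a metal to exactly those two C–H bonds.
- Retrosynthesis: cut the ring A O–S bond of a mesylate-protected target, then both ring B C–O bonds (C2'–O and C6'–O) back to a plain phenyl ketone, then the mesylate O–S bond.
- Further cuts: C1–C1' (Weinreb amide plus phenyl Grignard reagent) and C8=C9 (Wittig alkene, later hydrogenated), leading to vanillin, 8-bromooctanoic acid and bromobenzene.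
- Forward: phosphonium salt, Wittig joining of the chain to ring A, hydrogenation, Weinreb amide, phenyl ketone, mesylation, twofold ortho C–H hydroxylation, mesylate cleavage. Both rings are bought; none is built.
- Stereochemistry: the target has no stereocentre, and the Z/E mixture from the Wittig step is erased by hydrogenation.

Key step: step 7

Remark: alkene 5 is expected as a Z/E mixture (Z dominant) and is carried on unseparated; its SMILES shows the Z isomer.
Remark: in step 7 the two new ring B oxygens come from trifluoroacetate; water in the work-up only cleaves the two aryl esters.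

**Step 1**
Reactants: 1 8-bromooctanoic acid
Product: 2 (7-carboxyheptyl)triphenylphosphonium bromide
Conditions: PPh3, MeCN, reflux
Reagents that add atoms: triphenylphosphine, c1ccc(cc1)P(c1ccccc1)c1ccccc1
Why: SN2 alkylation of the phosphine by the primary bromide (phosphonium salt formation for a Wittig reaction) is clean because the free carboxylic acid does not react with PPh3.

**Step 2**
Reactants: 2 (7-carboxyheptyl)triphenylphosphonium bromide; 3 vanillin
Product: 5 (Z)-9-(4-hydroxy-3-methoxyphenyl)non-8-enoic acid (Z/E mixture), via ylide carboxylate 4 (not isolated)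
Conditions: 2 (1.5 equiv), KOtBu (4 equiv), THF, 0 °C; then 3, 0 °C to rt; aq HCl
Reagents that add atoms: none
Why: Wittig olefination in which the non-stabilised ylide 4 (two equivalents of base per phosphonium salt) adds to the aldehyde of vanillin, present as its potassium phenoxide (hence the extra base and the excess of ylide), and the oxaphosphetane collapses to the styrene, whose geometry does not matter.

**Step 3**
Reactants: 5 (Z)-9-(4-hydroxy-3-methoxyphenyl)non-8-enoic acid (Z/E mixture)
Product: 6 9-(4-hydroxy-3-methoxyphenyl)nonanoic acid
Conditions: H2 (1 atm), 10% Pd/C, EtOAc/EtOH, rt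
Reagents that add atoms: none
Why: heterogeneous catalytic hydrogenation of a disubstituted styrene-type alkene is fast at atmospheric pressure and leaves the arene, phenol and acid untouched, while removing the only stereo-element of the sequence.

**Step 4**
Reactants: 6 9-(4-hydroxy-3-methoxyphenyl)nonanoic acid
Product: 7 9-(4-hydroxy-3-methoxyphenyl)-N-methoxy-N-methylnonanamide
Conditions: MeNHOMe·HCl, EDC·HCl, HOBt, N-methylmorpholine, CH2Cl2, 0 °C to rt
Reagents that add atoms: N,O-dimethylhydroxylamine hydrochloride, CNOC.Cl
Why: carbodiimide amide coupling (Weinreb amide formation) in which the hydroxybenzotriazole active ester is captured much faster by the nucleophilic N,O-dimethylhydroxylamine than by the weakly nucleophilic guaiacol hydroxyl.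

**Step 5**
Reactants: 7 9-(4-hydroxy-3-methoxyphenyl)-N-methoxy-N-methylnonanamide; 8 bromobenzene
Product: 10 9-(4-hydroxy-3-methoxyphenyl)-1-phenylnonan-1-one, via phenylmagnesium bromide 9 (not isolated)
Conditions: 8 (3 equiv), Mg, THF, reflux; then 7, THF, 0 °C to rt; aq HCl
Reagents that add atoms: none
Why: Grignard formation followed by Weinreb ketone synthesis, in which one equivalent of 9 deprotonates the phenol and a further one adds to the amide to give a stable five-membered magnesium chelate that releases the ketone only on acidic work-up, so no tertiary alcohol should form.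

**Step 6**
Reactants: 10 9-(4-hydroxy-3-methoxyphenyl)-1-phenylnonan-1-one
Product: 11 2-methoxy-4-(9-oxo-9-phenylnonyl)phenyl methanesulfonate
Conditions: MsCl, Et3N, CH2Cl2, 0 °C
Reagents that add atoms: methanesulfonyl chloride, CS(=O)(=O)Cl
Why: O-sulfonylation of the phenol is selective because the aryl ketone does not react with MsCl/Et3N at 0 °C, and the mesylate is an acid-stable, electron-withdrawing mask that lowers the electron density of ring A for the oxidation to come.

**Step 7**
Reactants: 11 2-methoxy-4-(9-oxo-9-phenylnonyl)phenyl methanesulfonate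
Product: 14 4-[9-(2,6-dihydroxyphenyl)-9-oxononyl]-2-methoxyphenyl methanesulfonate, via mono(trifluoroacetate) 12 (not isolated), via bis(trifluoroacetate) 13 (not isolated)
Conditions: Pd(O2CCF3)2 (10–15 mol %), K2S2O8 (5 equiv), CF3CO2H/(CF3CO)2O 9:1, 60–70 °C; then H2O/MeOH, rt
Reagents that add atoms: trifluoroacetic acid, OC(=O)C(F)(F)F
Why: Proposed new method: the ketone oxygen binds divalent palladium and a trifluoroacetate-assisted concerted metalation–deprotonation at an ortho C–H of ring B gives a five-membered palladacycle, which persulfate oxidises to tetravalent palladium so that C–O reductive elimination releases aryl trifluoroacetate 12 and returns divalent palladium. Because the anhydride keeps the new oxygen as an ester, no phenol–carbonyl hydrogen bond locks the ketone away from the remaining ortho C–H, so rotation about the C1–C1' bond lets the same cycle run at C6' to give 13, and water then cleaves both esters. The closest known reaction type is the single ketone-directed ortho C–H hydroxylation of aryl ketones with Pd(O2CCF3)2 and K2S2O8 in CF3CO2H; the twofold version on a substrate carrying a second oxygenated arene is not established. No ring is closed and no stereocentre is formed. The selectivity needed is ring B ortho positions over ring A and the chain: the chelate secures the first, the mesylate deactivates ring A towards electrophilic palladation and one-electron oxidation, and each new phenol is masked as an electron-poor trifluoroacetate against over-oxidation.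

**Step 8**
Reactants: 14 4-[9-(2,6-dihydroxyphenyl)-9-oxononyl]-2-methoxyphenyl methanesulfonate
Product: 15 1-(2,6-dihydroxyphenyl)-9-(4-hydroxy-3-methoxyphenyl)nonan-1-one
Conditions: KOH, MeOH/H2O (degassed), 60 °C, argon; then aq HCl
Reagents that add atoms: none
Why: alkaline hydrolysis of an aryl methanesulfonate (hydroxide attack at sulfur or E1cB loss of sulfene) frees the ring A phenol, while ring B sits as an unreactive phenoxide and exclusion of air protects the electron-rich phenolates.

**Compound list**
1 | 8-bromooctanoic acid | OC(=O)CCCCCCCBr | starting material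
2 | (7-carboxyheptyl)triphenylphosphonium bromide | OC(=O)CCCCCCC[P+](c1ccccc1)(c1ccccc1)c1ccccc1.[Br-] | intermediate
3 | vanillin (4-hydroxy-3-methoxybenzaldehyde) | COc1cc(C=O)ccc1O | starting material
4 | potassium 8-(triphenylphosphoranylidene)octanoate (ylide carboxylate, formed in the flask) | [K+].[O-]C(=O)CCCCCCC=P(c1ccccc1)(c1ccccc1)c1ccccc1 | intermediate
5 | (Z)-9-(4-hydroxy-3-methoxyphenyl)non-8-enoic acid (Z/E mixture, Z drawn) | COc1cc(/C=C\CCCCCCC(=O)O)ccc1O | intermediate
6 | 9-(4-hydroxy-3-methoxyphenyl)nonanoic acid | COc1cc(CCCCCCCCC(=O)O)ccc1O | intermediate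
7 | 9-(4-hydroxy-3-methoxyphenyl)-N-methoxy-N-methylnonanamide | COc1cc(CCCCCCCCC(=O)N(C)OC)ccc1O | intermediate
8 | bromobenzene | Brc1ccccc1 | starting material
9 | phenylmagnesium bromide (formed in the flask) | Br[Mg]c1ccccc1 | intermediate
10 | 9-(4-hydroxy-3-methoxyphenyl)-1-phenylnonan-1-one | COc1cc(CCCCCCCCC(=O)c2ccccc2)ccc1O | intermediate
11 | 2-methoxy-4-(9-oxo-9-phenylnonyl)phenyl methanesulfonate | COc1cc(CCCCCCCCC(=O)c2ccccc2)ccc1OS(C)(=O)=O | intermediate
12 | 2-[9-(3-methoxy-4-methylsulfonyloxyphenyl)nonanoyl]phenyl trifluoroacetate (formed in the flask) | COc1cc(CCCCCCCCC(=O)c2ccccc2OC(=O)C(F)(F)F)ccc1OS(C)(=O)=O | intermediate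
13 | 2-[9-(3-methoxy-4-methylsulfonyloxyphenyl)nonanoyl]-1,3-phenylene bis(trifluoroacetate) (formed in the flask) | COc1cc(CCCCCCCCC(=O)c2c(OC(=O)C(F)(F)F)cccc2OC(=O)C(F)(F)F)ccc1OS(C)(=O)=O | intermediate
14 | 4-[9-(2,6-dihydroxyphenyl)-9-oxononyl]-2-methoxyphenyl methanesulfonate | COc1cc(CCCCCCCCC(=O)c2c(O)cccc2O)ccc1OS(C)(=O)=O | intermediate
15 | 1-(2,6-dihydroxyphenyl)-9-(4-hydroxy-3-methoxyphenyl)nonan-1-one (CNP0118788.0) | COc1cc(CCCCCCCCC(=O)c2c(O)cccc2O)ccc1O | target

**Count**
Total steps: 8. Longest linear sequence: 8 steps (1 → 2 → 5 → 6 → 7 → 10 → 11 → 14 → 15).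

**Steps most likely to fail**

Step 7 (proposed new method). The reaction may stall after the first C–O bond, because the ortho ester twists the carbonyl out of the ring plane and deactivates ring B. Ring A or its benzylic CH2 may be oxidised without direction. The enolisable ketone may condense with its own ortho ester in the hot acid. The fallback brings both ring B oxygens in ready-made by known chemistry; it sets out from Weinreb amide 7 and returns at target 15. Resorcinol is protected with MOMCl/iPr2NEt to give 1,3-bis(methoxymethoxy)benzene F1. Directed ortho-lithiation between the two acetal oxygens (n-BuLi, THF, 0 °C) gives 2,6-bis(methoxymethoxy)phenyllithium F2. Three equivalents of it (one is consumed by the phenol of 7) add to 7 to give 1-[2,6-bis(methoxymethoxy)phenyl]-9-(4-hydroxy-3-methoxyphenyl)nonan-1-one F3. HCl in MeOH at 50 °C removes both acetals and gives 15, so steps 5 to 8 are not needed.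

Step 2. The olefination may be sluggish and incomplete, because the para-phenoxide deactivates the aldehyde and the potassium salts of the ylide carboxylate and of vanillin are poorly soluble in THF. The fallback masks the phenol with a group that the next step removes anyway; it sets out from vanillin 3 and returns at acid 6. O-Benzylation (BnBr, K2CO3, DMF) gives 4-(benzyloxy)-3-methoxybenzaldehyde F4. Wittig reaction with ylide 4 (now two equivalents of KOtBu per phosphonium salt) gives (Z)-9-[4-(benzyloxy)-3-methoxyphenyl]non-8-enoic acid F5 as a Z/E mixture. Hydrogenation over 10% Pd/C saturates the alkene and cleaves the benzyl ether in one operation to give 6.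

Step 8. Cleavage of the S–O bond may be too slow at temperatures the ring B polyphenolate tolerates, or the phenolates may be degraded by air oxidation under hot alkali. The fallback changes the ring A mask to one removable by mild methanolysis; it sets out from phenol ketone 10 and returns at target 15. Acetylation (Ac2O, pyridine) gives 2-methoxy-4-(9-oxo-9-phenylnonyl)phenyl acetate F6. Hydroxylation under the conditions of step 7 proceeds through 2-[9-(4-acetoxy-3-methoxyphenyl)nonanoyl]phenyl trifluoroacetate F7 to 2-[9-(4-acetoxy-3-methoxyphenyl)nonanoyl]-1,3-phenylene bis(trifluoroacetate) F8. Any exchange of the acetate for a trifluoroacetate in the acidic medium is harmless. Treating the crude product with K2CO3 in MeOH at room temperature cleaves all three esters and gives 15.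

**Further compounds**
F1 | step 7 | 1,3-bis(methoxymethoxy)benzene | COCOc1cccc(OCOC)c1
F2 | step 7 | 2,6-bis(methoxymethoxy)phenyllithium | COCOc1cccc(OCOC)c1[Li]
F3 | step 7 | 1-[2,6-bis(methoxymethoxy)phenyl]-9-(4-hydroxy-3-methoxyphenyl)nonan-1-one | COCOc1cccc(OCOC)c1C(=O)CCCCCCCCc1ccc(O)c(OC)c1
F4 | step 2 | 4-(benzyloxy)-3-methoxybenzaldehyde | COc1cc(C=O)ccc1OCc1ccccc1
F5 | step 2 | (Z)-9-[4-(benzyloxy)-3-methoxyphenyl]non-8-enoic acid (Z/E mixture, Z drawn) | COc1cc(/C=C\CCCCCCC(=O)O)ccc1OCc1ccccc1
F6 | step 8 | 2-methoxy-4-(9-oxo-9-phenylnonyl)phenyl acetate | COc1cc(CCCCCCCCC(=O)c2ccccc2)ccc1OC(C)=O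
F7 | step 8 | 2-[9-(4-acetoxy-3-methoxyphenyl)nonanoyl]phenyl trifluoroacetate | COc1cc(CCCCCCCCC(=O)c2ccccc2OC(=O)C(F)(F)F)ccc1OC(C)=O
F8 | step 8 | 2-[9-(4-acetoxy-3-methoxyphenyl)nonanoyl]-1,3-phenylene bis(trifluoroacetate) | COc1cc(CCCCCCCCC(=O)c2c(OC(=O)C(F)(F)F)cccc2OC(=O)C(F)(F)F)ccc1OC(C)=O
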